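The target ring is read as a 2-substituted 1,4-benzoquinone at lower oxidation level: C3 and C6 carry the former quinone oxygens, C1 the benzoyloxymethyl arm, and the C4=C5 alkene of the cyclohexene ring is the unsubstituted quinone double bond. One catalytic enantioselective Diels–Alder reaction with cyclopentadiene masks C4=C5 inside a norbornene, makes two C–C bonds and four scaffold stereocentres, and gives the carbocycle a convex face from which hydride (C3, C6) and OsO4 (C1, C2) later set all permanent centres before cycloreversion returns C4=C5. The dienophile is 2-(benzoyloxymethyl)-1,4-benzoquinone, which already carries the C7 benzoate of the target, so no protecting group is spent.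

Key step: step 4

Numbering: C1–C7 of the target are kept for the quinone-derived carbons in all intermediates; Ca and Cb are the norbornene alkene carbons, Ca next to the bridgehead on C4 and Cb next to the bridgehead on C5.

Assumption: the catalyst antipode is chosen on the binding model in which the boron cation sits on the C3 carbonyl (conjugated through C2=C1 to the alkyl-bearing C1, hence the more basic one) syn to C4–H; should the first run show the opposite sense of induction, the (S)-prolinol-derived catalyst is taken and nothing else changes.

Step 1
Reactants: 1 2,5-dimethoxybenzyl alcohol; 2 benzoyl chloride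
Product: 3 2,5-dimethoxybenzyl benzoate
Conditions: 2 (1.1 equiv), Et3N (1.5 equiv), 4-(dimethylamino)pyridine (5 mol %), CH2Cl2, 0 °C → rt
Reagents that add atoms: none
Why: Amine-catalysed O-acylation (nucleophilic acyl substitution) of an unhindered primary benzylic alcohol by an acid chloride is reliable and installs the C7 benzoate that the target keeps; no stereocentre is formed.

Step 2
Reactants: 3 2,5-dimethoxybenzyl benzoate
Product: 4 2-(benzoyloxymethyl)-1,4-benzoquinone
Conditions: (NH4)2Ce(NO3)6 (2.5 equiv), MeCN–H2O (2:1), 0 °C, 15 min; used promptly
Reagents that add atoms: water, O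
Why: Oxidative demethylation of a 1,4-dimethoxyarene by tetravalent cerium (two one-electron oxidations, water adding at the ipso carbons, methanol leaving) gives the quinone within minutes under conditions that leave a benzoate ester untouched; no stereocentre is formed.

Step 3
Reactants: 5 dicyclopentadiene
Product: 6 cyclopenta-1,3-diene
Conditions: neat, 170–180 °C, distilled through a short column (bp 40–42 °C) into a −78 °C receiver; used the same day
Reagents that add atoms: none
Why: Thermal retro-Diels–Alder cracking of the dimer into two molecules of monomer, with removal of the volatile monomer by distillation, is the standard source of the diene, which is kept cold because it redimerises at room temperature; no stereocentre remains.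

Step 4
Reactants: 4 2-(benzoyloxymethyl)-1,4-benzoquinone; 6 cyclopenta-1,3-diene
Product: 7 (1R,2S,7R,8S)-4-(benzoyloxymethyl)tricyclo[6.2.1.0(2,7)]undeca-4,9-diene-3,6-dione (endo adduct: C4–H and C5–H cis, enedione ring folded under the new Ca=Cb bond)
Conditions: 6 (3 equiv), (R)-tetrahydro-1-(2-methylphenyl)-3,3-diphenyl-1H,3H-pyrrolo[1,2-c][1,3,2]oxazaborole (20 mol %) premixed with HNTf2 (16 mol %), CH2Cl2, −78 °C; pH 7 buffer quench, cold filtration through neutral silica, no exposure to acid or base
Reagents that add atoms: none
Why: The boron cation binds a quinone carbonyl through the lone pair syn to the adjacent ring C–H of the C4=C5 bond, lowers the LUMO, and cyclopentadiene adds to C4=C5 in a concerted, asynchronous [4+2] cycloaddition. The closest known reaction type is the oxazaborolidinium-catalysed Diels–Alder reaction of substituted 1,4-benzoquinones with dienes, cyclopentadiene included. The one new ring, the cyclohexene ring of the norbornene, closes by suprafacial [4+2] cycloaddition in which both σ-bonds (C4–bridgehead and C5–bridgehead) form in the same step. C4 and C5 are cis because the dienophile geometry is conserved, the two bridgeheads follow from the endo transition state (diene π-system over the bound enedione), and the absolute sense of all four comes from the catalyst, whose aryl groups screen one quinone face. The step needs site selectivity for C4=C5 over C1=C2, secured by the CH2OBz group that makes C1=C2 trisubstituted and hindered while C4=C5 alone offers an α-C–H on each carbon for catalyst binding, and endo selectivity, which is inherent to cyclopentadiene with Lewis-acid-bound quinones at −78 °C where the uncatalysed reaction is slow. Enantioface selection rests on preferential binding at the C3 carbonyl and is the main uncertainty of the route.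

Step 5
Reactants: 7 endo adduct
Product: 8 endo,endo-diol: both ketones of 7 reduced, C3–OH and C6–OH on the concave face (syn to Ca=Cb), C7 benzoate and both alkenes intact
Conditions: NaBH4 (2.2 equiv), CeCl3·7H2O (2.2 equiv), MeOH–CH2Cl2 (3:1), −78 → −20 °C
Reagents that add atoms: none
Why: Luche reduction gives 1,2-reduction of both enone carbonyls without conjugate reduction or ester cleavage, hydride arriving on the open convex face of the cis-fused ring so that both new carbinol centres (C3, C6) carry hydroxyl on the concave face.

Step 6
Reactants: 8 endo,endo-diol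
Product: 9 bromoether: C3–O bonded to Ca (endo) in a tetrahydrofuran ring, Br exo on Cb, C6–OH free, C1=C2 and C7 benzoate intact
Conditions: N-bromosuccinimide (1.05 equiv), CH2Cl2, 0 °C, dark
Reagents that add atoms: N-bromosuccinimide, O=C1CCC(=O)N1Br
Why: Bromoetherification: bromonium forms on the exo face of the strained norbornene alkene (far more reactive than the hindered, electron-poor C1=C2) and a concave-face hydroxyl opens it anti, fixing Ca (O endo) and Cb (Br exo); closure through C3–OH is expected to be preferred because it is the less encumbered hydroxyl and the terminal donor of the O3–H···O6–H···O=C hydrogen-bond chain in CH2Cl2, whereas C6–OH is inductively deactivated by the neighbouring CH2OBz arm, and any regioisomer is separated and returned to 8 under the zinc conditions of step 10.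

Step 7
Reactants: 9 bromoether
Product: 10 C6 methyl ether of 9
Conditions: Me3OBF4 (3 equiv), 1,8-bis(dimethylamino)naphthalene (3.5 equiv), 4 Å molecular sieves, CH2Cl2, 0 °C → rt
Reagents that add atoms: trimethyloxonium tetrafluoroborate, C[O+](C)C.F[B-](F)(F)F
Why: O-Alkylation with a trialkyloxonium salt and a hindered non-nucleophilic amine methylates the only free hydroxyl without ever forming an alkoxide, so the neighbouring C7 benzoate cannot migrate and the alkyl bromide is untouched; the C6 configuration is retained because its C–O bond is not broken.

Step 8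
Reactants: 10 methyl ether
Product: 11 1,2-diol: C1–OH (tertiary) and C2–OH cis to each other on the convex face, trans to the C3 and C6 oxygens; CH2OBz on C1 on the concave face
Conditions: OsO4 (5 mol %), N-methylmorpholine N-oxide (2 equiv), acetone–H2O (5:1), rt
Reagents that add atoms: osmium tetroxide, O=[Os](=O)(=O)=O; N-methylmorpholine N-oxide, C[N+]1([O-])CCOCC1; water, O
Why: Catalytic syn-dihydroxylation ([3+2] addition of OsO4, then osmate hydrolysis) of the only remaining alkene takes place on the convex face, anti to the cage and to both allylic C–O bonds, which sets C1 and C2 cis to each other and trans to the C3/C6 oxygens.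

Step 9
Reactants: 11 1,2-diol
Product: 12 2-O-acetate of 11 (C1–OH free)
Conditions: Ac2O (1.2 equiv), pyridine, 4-(dimethylamino)pyridine (5 mol %), CH2Cl2, 0 °C → rt
Reagents that add atoms: acetic anhydride, CC(=O)OC(C)=O
Why: Amine-catalysed acylation discriminates between the secondary C2 hydroxyl and the tertiary, fully substituted C1 hydroxyl, so a slight excess of anhydride gives the 2-O-acetate only; no stereocentre changes.

Step 10
Reactants: 12 acetate
Product: 13 norbornene carbinol: Ca=Cb restored, C3–OH free on the concave face, C2–OAc, C1–OH, C6–OMe, C7–OBz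
Conditions: Zn dust (activated, 10 equiv), AcOH–THF (1:3), rt → 40 °C
Reagents that add atoms: none
Why: Reductive elimination of the β-bromo ether by zerovalent zinc (insertion into C–Br, then expulsion of the β-alkoxide) regenerates the norbornene alkene and the C3 hydroxyl under mildly acidic conditions in which the esters and the methyl ether persist and the liberated alkoxide is protonated before the C2 acetate can migrate; the Ca and Cb centres vanish and all others are untouched.

Step 11
Reactants: 13 norbornene carbinol; 2 benzoyl chloride
Product: 14 3-O-benzoate of 13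
Conditions: 2 (1.5 equiv), pyridine, 4-(dimethylamino)pyridine (10 mol %), CH2Cl2, 0 °C → rt
Reagents that add atoms: none
Why: Acylation of the single secondary hydroxyl (C3) by the acid chloride proceeds with retention at C3, while the tertiary C1 hydroxyl does not react under these conditions.

Step 12
Reactants: 14 benzoate
Product: 15 [(1R,2S,3R,6S)-2-acetoxy-3-benzoyloxy-1-hydroxy-6-methoxycyclohex-4-en-1-yl]methyl benzoate (target)
Conditions: Ph2O (degassed, dilute), 250 °C, argon stream, 20–40 min
Reagents that add atoms: none
Why: Thermal retro-Diels–Alder reaction releases cyclopentadiene (swept out in the gas stream) and returns the C4=C5 alkene, deleting the four scaffold centres while C1, C2, C3 and C6, which take no part in the pericyclic process, keep their configuration.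

Compound list
1 | 2,5-dimethoxybenzyl alcohol | COc1ccc(OC)c(CO)c1 | starting material
2 | benzoyl chloride | O=C(Cl)c1ccccc1 | starting material
3 | 2,5-dimethoxybenzyl benzoate | COc1ccc(OC)c(COC(=O)c2ccccc2)c1 | intermediate
4 | 2-(benzoyloxymethyl)-1,4-benzoquinone | O=C1C=CC(=O)C(COC(=O)c2ccccc2)=C1 | intermediate
5 | dicyclopentadiene | C1C=CC2C1C1CC2C=C1 | starting material
6 | cyclopenta-1,3-diene | C1C=CC=C1 | intermediate
7 | (1R,2S,7R,8S)-4-(benzoyloxymethyl)tricyclo[6.2.1.0(2,7)]undeca-4,9-diene-3,6-dione, endo | O=C1C=C(COC(=O)c2ccccc2)C(=O)[C@@H]2[C@H]1[C@@H]1C=C[C@H]2C1 | intermediate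
8 | endo,endo-3,6-diol of 7 (both OH on the concave face) | O[C@H]1C=C(COC(=O)c2ccccc2)[C@@H](O)[C@@H]2[C@H]1[C@@H]1C=C[C@H]2C1 | intermediate
9 | bromoether (C3–O–Ca endo, Br exo on Cb, C6–OH free) | O3[C@H]1C=C(COC(=O)c2ccccc2)[C@@H](O)[C@@H]2[C@H]1[C@@H]1[C@H]3[C@@H](Br)[C@H]2C1 | intermediate
10 | C6 methyl ether of 9 | O3[C@H]1C=C(COC(=O)c2ccccc2)[C@@H](OC)[C@@H]2[C@H]1[C@@H]1[C@H]3[C@@H](Br)[C@H]2C1 | intermediate
11 | convex-face 1,2-diol of 10 | O3[C@H]1[C@H](O)[C@@](O)(COC(=O)c2ccccc2)[C@@H](OC)[C@@H]2[C@H]1[C@@H]1[C@H]3[C@@H](Br)[C@H]2C1 | intermediate
12 | 2-O-acetate of 11 | O3[C@H]1[C@H](OC(C)=O)[C@@](O)(COC(=O)c2ccccc2)[C@@H](OC)[C@@H]2[C@H]1[C@@H]1[C@H]3[C@@H](Br)[C@H]2C1 | intermediate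
13 | norbornene carbinol (C3–OH free, Ca=Cb restored) | O[C@H]1[C@H](OC(C)=O)[C@@](O)(COC(=O)c2ccccc2)[C@@H](OC)[C@@H]2[C@H]1[C@@H]1C=C[C@H]2C1 | intermediate
14 | 3-O-benzoate of 13 | O=C(c1ccccc1)O[C@H]1[C@H](OC(C)=O)[C@@](O)(COC(=O)c2ccccc2)[C@@H](OC)[C@@H]2[C@H]1[C@@H]1C=C[C@H]2C1 | intermediate
15 | [(1R,2S,3R,6S)-2-acetoxy-3-benzoyloxy-1-hydroxy-6-methoxycyclohex-4-en-1-yl]methyl benzoate | CO[C@H]1C=C[C@@H](OC(=O)c2ccccc2)[C@H](OC(C)=O)[C@@]1(O)COC(=O)c1ccccc1 | target

Total step count: 12 (step 3 prepares the diene).
Longest linear sequence: 11 steps (1 → 15 through steps 1, 2 and 4–12).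

Steps most likely to fail

Step 4. The two quinone carbonyls differ only slightly in basicity, so the catalyst may bind both and erode enantiocontrol; uncatalysed cycloaddition or tautomerisation of the adduct to the hydroquinone would add to the loss. The fallback replaces asymmetric catalysis by resolution. It sets out from 4 and 6: uncatalysed cycloaddition (CH2Cl2, −20 → 0 °C) should give the racemic endo adduct F1, Luche reduction as in step 5 the racemic diol F2, and preparative chromatography on an amylose tris(3,5-dimethylphenylcarbamate) phase separates the wanted enantiomer. The route is rejoined at 8.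

Step 6. Site selectivity between the two concave-face hydroxyls may be poor, with ether closure through C6–OH competing with closure through C3–OH. The fallback removes the choice by tying O6 to O7 first, and sets out from 8. K2CO3 in MeOH cleaves the benzoate to give the triol F3. 2,2-Dimethoxypropane with pyridinium p-toluenesulfonate, under equilibrating conditions, should close the six-membered acetonide F4 across the C6/C7 1,3-diol in preference to the seven-membered alternative through O3, leaving the C3 hydroxyl free. N-Bromosuccinimide can then close only through C3–OH, giving the bromoether F5. Aqueous AcOH (80%, rt) releases the diol F6, and BzCl (1.05 equiv) with 2,4,6-collidine at −40 °C benzoylates the primary C7 hydroxyl selectively. The route is rejoined at 9.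

Step 12. At 250 °C an acyl group may migrate onto the free tertiary C1 hydroxyl, benzoic or acetic acid may be lost with aromatisation, or the allylic benzoate may shift. The fallback caps the hydroxyl before thermolysis and sets out from 14: Me3SiOTf with 2,6-lutidine (CH2Cl2, −78 °C) gives the silyl ether F7; cycloreversion by flash vacuum pyrolysis (about 450 °C, short contact time) gives the silylated cyclohexene F8; HF·pyridine in THF at 0 °C removes the silyl group. The route is rejoined at 15.

Further compounds
F1 | step 4 | racemic endo adduct (racemate of 7; relative configuration as drawn) | O=C1C=C(COC(=O)c2ccccc2)C(=O)[C@@H]2[C@H]1[C@@H]1C=C[C@H]2C1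
F2 | step 4 | racemic endo,endo-diol (racemate of 8; relative configuration as drawn) | O[C@H]1C=C(COC(=O)c2ccccc2)[C@@H](O)[C@@H]2[C@H]1[C@@H]1C=C[C@H]2C1
F3 | step 6 | triol (8 without the benzoyl group) | O[C@H]1C=C(CO)[C@@H](O)[C@@H]2[C@H]1[C@@H]1C=C[C@H]2C1
F4 | step 6 | C6/C7 acetonide of the triol (C3–OH free) | O[C@H]1C=C3COC(C)(C)O[C@H]3[C@@H]2[C@H]1[C@@H]1C=C[C@H]2C1
F5 | step 6 | bromoether of the acetonide (C3–O–Ca endo, Br exo on Cb) | O4[C@H]1C=C3COC(C)(C)O[C@H]3[C@@H]2[C@H]1[C@@H]1[C@H]4[C@@H](Br)[C@H]2C1
F6 | step 6 | bromoether diol (C6–OH and C7–OH free) | O3[C@H]1C=C(CO)[C@@H](O)[C@@H]2[C@H]1[C@@H]1[C@H]3[C@@H](Br)[C@H]2C1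
F7 | step 12 | 1-O-trimethylsilyl ether of 14 | O=C(c1ccccc1)O[C@H]1[C@H](OC(C)=O)[C@@](O[Si](C)(C)C)(COC(=O)c2ccccc2)[C@@H](OC)[C@@H]2[C@H]1[C@@H]1C=C[C@H]2C1
F8 | step 12 | 1-O-trimethylsilyl ether of 15 | CO[C@H]1C=C[C@@H](OC(=O)c2ccccc2)[C@H](OC(C)=O)[C@@]1(O[Si](C)(C)C)COC(=O)c1ccccc1
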